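## The problem

Mallopallidol 24 is an unsymmetrical methylene-bridged dimer of two fully substituted phloroglucinol-derived rings and has no stereocentre, so the whole task is one of regiochemistry. Ring A is a C-methyl isobutyrylphloroglucinol whose oxygen para to the acyl group is a methyl ether, flanked by the C-methyl group and the bridge; ring B is a 5,7-dihydroxy-2,2,6-trimethylchroman-4-one joined to the bridge through C8. Ring B carries oxygens at C5, C7 and C8a, but only the C8a oxygen belongs to the pyranone, and because C5 and C8a both flank C4a, annulation of an undifferentiated ring would give two chromanone regioisomers. Joining two different phloroglucinols with a one-carbon electrophile gives homo- and hetero-dimers, so the bridge carbon is better brought in as a CH2 group already bonded to one ring. The bis(ortho-hydroxyaryl)methane unit is fragile: base opens it through an ortho-quinone methide, hot acid causes ipso-protonation, bridge scission or xanthene closure, and the free polyphenol is easily oxidised, so the ring A phenols should stay masked until the last step. The feature that allows a convergent solution is the pattern of ring B: the C7 hydroxyl lies between the C6 methyl group and the C8 benzylic carbon, oxygens sit at both meta positions (C5 and C8a), and C4a carries hydrogen. This is the resorcinol pattern formed when a siloxyalkyne and a 3-alkoxy-4-alkylcyclobutenone are combined in a Danheiser benzannulation, and in that reaction the two meta oxygens come from different reactants.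

## Retrosynthesis

Target 24 from chromanone 23. The last operation cuts only O–C bonds: the two benzyl ethers on ring A and the ethyl ether at C5 of 23. The ethyl ether is peri to the C4 carbonyl, so a chelating boron halide can remove it while the ring A methyl ether, which has no carbonyl neighbour, is kept. Ending with a deprotection keeps the base- and acid-labile free bis-phenol out of every earlier step.

Chromanone 23 from resorcinol 20 and 3-methylbut-2-enoic acid 21. The pyranone is cut at C4a–C4 and O1–C2, with the aryl enone 22 as the intermediate of the forward reaction. This cut is preferred over building the chromanone first and bridging later, because in 20 the only unsubstituted carbon of either ring is C4a and its only free ortho hydroxyl is at C8a. Site and direction of annulation are thus fixed by the substrate. The forward reaction must be a Friedel–Crafts acylation mild enough for the bridge and the benzyl ethers.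

Resorcinol 20 from silyl ether 19. Only the O–Si bond is cut. The fluoride step is trivial; its purpose is to release the C8a oxygen, and only that oxygen, next to C4a.

Silyl ether 19 from siloxyalkyne 10 and cyclobutenone 14 (key disconnection). Ring B is taken apart at C7–C8, C4a–C8a and C6–C7. Siloxyalkyne 10 supplies C8 and C8a with the silyloxy group. 3-Ethoxy-4-methylcyclobut-2-en-1-one 14 supplies C4a, C5 with its ethoxy group, C6 with its methyl group, and C7 as the carbonyl carbon. Compared with a formaldehyde-type union of two phloroglucinols, this cut removes the statistical coupling, delivers the C5 and C8a oxygens with different groups, and leaves C4a unsubstituted. The precursors are a single aromatic ring with a three-carbon side chain and a four-carbon ring made in one step. The forward reaction must be regiospecific in its [2+2] step and must tolerate the hindered ring A ketone.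

Cyclobutenone 14 from propanoyl chloride 11 and ethoxyacetylene 12. The four-membered ring is cut across C1–C2 and C3–C4 into methylketene 13, generated from 11, and the ynol ether 12. Both are commodity reagents, and the polarity of the ynol ether fixes the 3-ethoxy-4-methyl pattern.

Siloxyalkyne 10 from terminal alkyne 7. The C–O bond of the ynol ether is cut. Oxidation of the lithium acetylide 8 to the ynolate 9 and O-silylation is a one-flask operation. It is preferred to an ester homologation, which would need alkyllithium reagents next to the ketone.

Alkyne 7 from phenol 4 and propargyl bromide 5. The benzyl ethers are removed to give diol 6, and the aryl–CH2 bond is then cut. Phenol 4 has one free ring carbon, so C-alkylation can occur at only one site. Benzyl is chosen because it survives amide base, thermolysis and fluoride, and because a protected ring A cannot act as the leaving group in base-induced bridge scission.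

Phenol 4 from 2-methylphloroglucinol 1 and 2-methylpropanoyl chloride 2. The methyl ether is cut to give triol 3, and the aryl–acyl bond is cut to give 1 and 2. The acyl group is introduced first because it makes the para hydroxyl the most acidic and the only non-chelated one, which directs the single O-methylation.

## Roads not taken

Alternative 1: The gem-dimethyl carbon C2 is cut at both C2–CH3 bonds and traced to the lactone carbonyl of the ring B 4-methoxycoumarin A1. In the forward key step two equivalents of CH3Li with CeCl3 would add to the lactone of A1 and open it to the enol ether phenol A2, the product of the key step. Acid would then unmask the ketone of A2 and close the pyranone.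

The merits are real. In A1 the C8a oxygen is the ring oxygen from the outset, coumarin chemistry is robust, and all steps are ionic and need neither thermolysis nor a sensitive ynol ether. In these respects this road is better than the chosen plan.

The weak points lie elsewhere. The lactone of A1 is a vinylogous carbonate, so attack at C4 and conjugate addition compete with the double 1,2-addition. Methyllithium excludes the ring A ketone, so A2 lacks the isobutyryl group, and a late Friedel–Crafts acylation of ring A would be needed beside four benzyl ethers and an acid-labile bridge. Most importantly, the cut does not say how A1 is made: the unsymmetrical diarylmethane bond and the distinction between the C5 and C8a oxygens are moved into the coumarin synthesis. The chosen plan sets against the robustness of A1 that it makes the aryl–CH2–aryl connection, ring B and the oxygen differentiation in one convergent step and carries the ketone throughout.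

Alternative 2: The same benzannulation logic is applied to ring A. The ring B-substituted cyclobutenone A3 and 1-methoxyprop-1-yne A4 would be heated to give the diarylmethane A5, the product of the key step, with the chromanone already in place.

The ring A methyl ether would come regiospecifically from A4, which is better than a selective O-methylation. The pyranone would be closed on a simple phloroglucinol before any acid-sensitive bridge exists, which removes the most delicate late step of the chosen plan.

Against this, A3 is a 2-substituted 3-ethoxycyclobutenone that must itself be made by a ketene cycloaddition onto an ynol ether carried by the chromanone, so two consecutive cycloadditions are run on advanced material. The alkyne A4 is volatile and not a routine stock reagent. The product A5 still lacks the isobutyryl group, so a Friedel–Crafts acylation on ring A with the bridge installed is required, followed by selective de-ethylation. The length is similar. The chosen plan sets against the merits of A5 that its cyclobutenone is a one-step, four-carbon reagent, that the complex partner is reached from a terminal alkyne in one operation, and that no ring A acylation is needed after the union.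

Alternative 3: The C8a–O and C4a–C4 bonds are cut together. The aryne generated with CsF from the ortho-silylaryl triflate A6 would insert into the C–O bond of 3-methylbutanoic acid A7 and give the ortho-hydroxyaryl ketone A8, the product of the key step.

Both ortho substituents would arrive in one step, ring A is complete in A6, and the C5 alkoxy group directs the oxygen nucleophile to the distal aryne carbon C8a. The inherent regiocontrol is as good as that of the chosen plan.

The weak points are these. The triflate A6 is a fully substituted ring whose preparation already requires the C8a oxygen to be singled out, so the differentiation problem is solved beforehand by other means. The aryne from A6 is flanked by a benzyloxy group and the bulky diarylmethane carbon. O-Arylation of the acid A7 without acyl transfer is a known competing course. The acyl chain delivered by A7 is saturated, so A8 carries a 3-methylbutanoyl group, and pyranone closure would need an additional ketone desaturation beside a free phenol. The route is longer and the union of the two rings is again left to earlier steps, whereas the chosen plan obtains the differentiation as a direct consequence of ring construction.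

Key step: step 7

Assumption: cyclobutenone 14 is used as the racemate because its only stereocentre becomes the aromatic carbon C6 in step 7; ethoxyacetylene is handled as its commercial hexane solution.

## Steps

Step 1
Reactants: 1 2-methylphloroglucinol (2-methylbenzene-1,3,5-triol); 2 2-methylpropanoyl chloride
Product: 3 1-(2,4,6-trihydroxy-3-methylphenyl)-2-methylpropan-1-one
Conditions: AlCl3 (4 equiv), PhNO2/CH2Cl2, 0 °C to 40 °C; then ice and 2 M HCl
Reagents that add atoms: none
Why: Friedel–Crafts C-acylation of a phloroglucinol; the two free ring positions of 1 are equivalent and the first acyl group deactivates the ring, so mono-acylation should dominate.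

Step 2
Reactants: 3 1-(2,4,6-trihydroxy-3-methylphenyl)-2-methylpropan-1-one
Product: 4 1-(2,6-dihydroxy-4-methoxy-3-methylphenyl)-2-methylpropan-1-one
Conditions: (CH3O)2SO2 (1.0 equiv), K2CO3 (1.1 equiv), acetone, rt
Reagents that add atoms: dimethyl sulfate, COS(=O)(=O)OC
Why: Williamson O-methylation with limiting electrophile; the para hydroxyl is the most acidic (vinylogous acid) and is not held in a hydrogen bond to the carbonyl, so it should react first.

Step 3
Reactants: 4 1-(2,6-dihydroxy-4-methoxy-3-methylphenyl)-2-methylpropan-1-one; 5 propargyl bromide (3-bromoprop-1-yne)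
Product: 6 1-[2,6-dihydroxy-4-methoxy-3-methyl-5-(prop-2-yn-1-yl)phenyl]-2-methylpropan-1-one
Conditions: 10% aq. KOH, 0 °C to rt, slow addition of 5 (toluene solution)
Reagents that add atoms: none
Why: C-alkylation of an acylphloroglucinol phenoxide in water, the manifold used for C-prenylation of such ketones; hydrogen bonding to the phenoxide oxygens favours attack through carbon, and only one ring carbon is free to rearomatise after alkylation.

Step 4
Reactants: 6 1-[2,6-dihydroxy-4-methoxy-3-methyl-5-(prop-2-yn-1-yl)phenyl]-2-methylpropan-1-one
Product: 7 1-[2,6-bis(benzyloxy)-4-methoxy-3-methyl-5-(prop-2-yn-1-yl)phenyl]-2-methylpropan-1-one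
Conditions: BnBr (3 equiv), Cs2CO3 (3 equiv), DMF, rt
Reagents that add atoms: benzyl bromide, BrCc1ccccc1
Why: Williamson etherification of both chelated phenols; Cs2CO3 in DMF allows room temperature, which should keep the ortho-propargyl phenoxide from cycloisomerising to a benzofuran.

Step 5
Reactants: 7 1-[2,6-bis(benzyloxy)-4-methoxy-3-methyl-5-(prop-2-yn-1-yl)phenyl]-2-methylpropan-1-one
Product: 10 1-[2,6-bis(benzyloxy)-4-methoxy-3-methyl-5-{3-[(triisopropylsilyl)oxy]prop-2-yn-1-yl}phenyl]-2-methylpropan-1-one, via lithium acetylide 8 (not isolated), via lithium ynolate 9 (not isolated)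
Conditions: LiN(SiMe3)2 (1.1 equiv), THF, −78 °C; LiOOt-Bu (1.1 equiv, from t-BuOOH and LiN(SiMe3)2), −78 to 0 °C; i-Pr3SiOTf (1.3 equiv), −78 to 0 °C
Reagents that add atoms: tert-butyl hydroperoxide, CC(C)(C)OO; triisopropylsilyl trifluoromethanesulfonate, CC(C)[Si](OS(=O)(=O)C(F)(F)F)(C(C)C)C(C)C
Why: Oxidation of a lithium acetylide to the ynolate by electrophilic oxygen transfer from lithium tert-butyl peroxide, then O-silylation by the bulky silyl triflate, the standard one-flask route to triisopropylsilyloxyalkynes; the ring A ketone is an isopropyl ketone twisted between two ortho benzyloxy groups and should resist both enolisation and addition at these temperatures.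

Step 6
Reactants: 11 propanoyl chloride; 12 ethoxyacetylene (ethoxyethyne)
Product: 14 3-ethoxy-4-methylcyclobut-2-en-1-one (racemic), via methylketene 13 (not isolated)
Conditions: Et3N (1.2 equiv), Et2O, 0 °C to rt, slow addition of 11 to 12 (2 equiv) and Et3N
Reagents that add atoms: none
Why: Dehydrochlorination gives methylketene, which is trapped by the strongly nucleophilic ynol ether in a [2+2] ketene–alkyne cycloaddition; the ketene carbonyl carbon bonds to the unsubstituted alkyne carbon, which places ethoxy at C3 and methyl at the sp3 carbon C4.

Step 7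
Reactants: 10 1-[2,6-bis(benzyloxy)-4-methoxy-3-methyl-5-{3-[(triisopropylsilyl)oxy]prop-2-yn-1-yl}phenyl]-2-methylpropan-1-one; 14 3-ethoxy-4-methylcyclobut-2-en-1-one
Product: 19 1-[2,6-bis(benzyloxy)-3-{[4-ethoxy-2-hydroxy-3-methyl-6-(triisopropylsilyloxy)phenyl]methyl}-4-methoxy-5-methylphenyl]-2-methylpropan-1-one, via vinylketene 15 (not isolated), via vinylcyclobutenone 16 (not isolated), via dienylketene 17 (not isolated), via cyclohexadienone 18 (not isolated)
Conditions: 14 (1.3 equiv), toluene (0.3 M), 80 °C then 110 °C, sealed tube, Ar
Reagents that add atoms: none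
Why: Danheiser benzannulation of a cyclobutenone with a siloxyalkyne, a pericyclic cascade established for this pair of reactant classes. Thermal 4π electrocyclic opening of 14 gives vinylketene 15, whose ketene C=C bond adds to the siloxyalkyne in a [2+2] cycloaddition to give the 4-vinylcyclobutenone 16, forming C7–C8 and C4a–C8a. A second 4π opening gives dienylketene 17, and ring B closes by thermal disrotatory 6π electrocyclisation, which forms C6–C7; tautomerisation of cyclohexadienone 18 gives the phenol. No stereocentre is created, since the sp3 centres of 14, 16 and 18 all become aromatic carbons. The selectivity required is the orientation of the [2+2] step, and it is secured by the polarisation of the ynol ether: its nucleophilic β-carbon, which bears the ring A methylene, bonds to the electrophilic ketene carbonyl carbon. This places the silyloxy carbon at C8a, meta to the new C7 hydroxyl, and the ethoxy carbon at C5. Chemoselectivity rests on the much higher nucleophilicity of the siloxyalkyne compared with the hindered ring A ketone, and the benzyl ethers are inert to neutral thermolysis. The new phenol is flanked by two substituents, which should slow its acylation by excess 15.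

Step 8
Reactants: 19 1-[2,6-bis(benzyloxy)-3-{[4-ethoxy-2-hydroxy-3-methyl-6-(triisopropylsilyloxy)phenyl]methyl}-4-methoxy-5-methylphenyl]-2-methylpropan-1-one
Product: 20 1-[2,6-bis(benzyloxy)-3-[(4-ethoxy-2,6-dihydroxy-3-methylphenyl)methyl]-4-methoxy-5-methylphenyl]-2-methylpropan-1-one
Conditions: n-Bu4NF (1.1 equiv), AcOH (1.1 equiv), THF, 0 °C
Reagents that add atoms: none
Why: Fluoride cleavage of an aryl silyl ether, buffered with acetic acid so that the resorcinol is not left as a basic phenoxide; it frees the C8a hydroxyl, the only oxygen ortho to C4a that is not alkylated.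

Step 9
Reactants: 20 1-[2,6-bis(benzyloxy)-3-[(4-ethoxy-2,6-dihydroxy-3-methylphenyl)methyl]-4-methoxy-5-methylphenyl]-2-methylpropan-1-one; 21 3-methylbut-2-enoic acid
Product: 23 8-{[2,4-bis(benzyloxy)-6-methoxy-5-methyl-3-(2-methylpropanoyl)phenyl]methyl}-5-ethoxy-7-hydroxy-2,2,6-trimethyl-2,3-dihydro-4H-chromen-4-one, via aryl enone 22 (not isolated)
Conditions: 21 (1.2 equiv), ZnCl2 (2 equiv), POCl3, rt to 40 °C; then ice-water
Reagents that add atoms: none
Why: Friedel–Crafts acylation by the activated acid at C4a, the only unsubstituted carbon of ring B (ring A is hexasubstituted), followed by 6-endo-trig oxa-Michael addition of the C8a hydroxyl to the enone, the established one-flask 2,2-dimethylchromanone annulation of resorcinols; C5 carries ethoxy, so closure can only involve the C8a oxygen.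

Step 10
Reactants: 23 8-{[2,4-bis(benzyloxy)-6-methoxy-5-methyl-3-(2-methylpropanoyl)phenyl]methyl}-5-ethoxy-7-hydroxy-2,2,6-trimethyl-2,3-dihydro-4H-chromen-4-one
Product: 24 mallopallidol, 5,7-dihydroxy-8-{[2,4-dihydroxy-6-methoxy-5-methyl-3-(2-methylpropanoyl)phenyl]methyl}-2,2,6-trimethyl-2,3-dihydro-4H-chromen-4-one
Conditions: BCl3 (1 M in CH2Cl2, 8 equiv), C6HMe5 (6 equiv), CH2Cl2, −78 to 0 °C; MeOH quench, then aqueous work-up
Reagents that add atoms: none
Why: BCl3 with pentamethylbenzene as cation scavenger cleaves aryl benzyl ethers at low temperature, and the C5 ethyl ether, peri to the chromanone carbonyl, is removed by chelation-assisted dealkylation; the ring A methyl ether has no neighbouring carbonyl to chelate boron and should remain.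

## Compound list

In the names below, Ar stands for 2,4-bis(benzyloxy)-6-methoxy-5-methyl-3-(2-methylpropanoyl)phenyl.

1 | 2-methylphloroglucinol (2-methylbenzene-1,3,5-triol) | Cc1c(O)cc(O)cc1O | starting material
2 | 2-methylpropanoyl chloride | CC(C)C(=O)Cl | starting material
3 | 1-(2,4,6-trihydroxy-3-methylphenyl)-2-methylpropan-1-one | CC(C)C(=O)c1c(O)cc(O)c(C)c1O | intermediate
4 | 1-(2,6-dihydroxy-4-methoxy-3-methylphenyl)-2-methylpropan-1-one | CC(C)C(=O)c1c(O)cc(OC)c(C)c1O | intermediate
5 | propargyl bromide (3-bromoprop-1-yne) | C#CCBr | starting material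
6 | 1-[2,6-dihydroxy-4-methoxy-3-methyl-5-(prop-2-yn-1-yl)phenyl]-2-methylpropan-1-one | CC(C)C(=O)c1c(O)c(CC#C)c(OC)c(C)c1O | intermediate
7 | 1-[2,6-bis(benzyloxy)-4-methoxy-3-methyl-5-(prop-2-yn-1-yl)phenyl]-2-methylpropan-1-one | CC(C)C(=O)c1c(OCc2ccccc2)c(CC#C)c(OC)c(C)c1OCc1ccccc1 | intermediate
8 | lithium acetylide of 7 (not isolated) | [Li]C#CCc1c(OC)c(C)c(OCc2ccccc2)c(C(=O)C(C)C)c1OCc1ccccc1 | intermediate
9 | lithium ynolate, lithium 3-Ar-prop-1-yn-1-olate (not isolated) | [Li]OC#CCc1c(OC)c(C)c(OCc2ccccc2)c(C(=O)C(C)C)c1OCc1ccccc1 | intermediate
10 | 1-[2,6-bis(benzyloxy)-4-methoxy-3-methyl-5-{3-[(triisopropylsilyl)oxy]prop-2-yn-1-yl}phenyl]-2-methylpropan-1-one | CC(C)[Si](OC#CCc1c(OC)c(C)c(OCc2ccccc2)c(C(=O)C(C)C)c1OCc1ccccc1)(C(C)C)C(C)C | intermediate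
11 | propanoyl chloride | CCC(=O)Cl | starting material
12 | ethoxyacetylene (ethoxyethyne) | CCOC#C | starting material
13 | methylketene (prop-1-en-1-one; not isolated) | CC=C=O | intermediate
14 | 3-ethoxy-4-methylcyclobut-2-en-1-one (racemic) | CCOC1=CC(=O)C1C | intermediate
15 | vinylketene, 3-ethoxypenta-1,3-dien-1-one (alkene geometry not fixed; not isolated) | CCOC(=CC)C=C=O | intermediate
16 | 4-(1-ethoxyprop-1-en-1-yl)-2-(ArCH2)-3-[(triisopropylsilyl)oxy]cyclobut-2-en-1-one (racemic; not isolated) | CCOC(=CC)C1C(=O)C(Cc2c(OC)c(C)c(OCc3ccccc3)c(C(=O)C(C)C)c2OCc2ccccc2)=C1O[Si](C(C)C)(C(C)C)C(C)C | intermediate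
17 | dienylketene, 5-ethoxy-2-(ArCH2)-3-[(triisopropylsilyl)oxy]hepta-1,3,5-trien-1-one (not isolated) | CCOC(=CC)C=C(O[Si](C(C)C)(C(C)C)C(C)C)C(=C=O)Cc1c(OC)c(C)c(OCc2ccccc2)c(C(=O)C(C)C)c1OCc1ccccc1 | intermediate
18 | 5-ethoxy-6-methyl-2-(ArCH2)-3-[(triisopropylsilyl)oxy]cyclohexa-2,4-dien-1-one (racemic; not isolated) | CCOC1=CC(O[Si](C(C)C)(C(C)C)C(C)C)=C(Cc2c(OC)c(C)c(OCc3ccccc3)c(C(=O)C(C)C)c2OCc2ccccc2)C(=O)C1C | intermediate
19 | 1-[2,6-bis(benzyloxy)-3-{[4-ethoxy-2-hydroxy-3-methyl-6-(triisopropylsilyloxy)phenyl]methyl}-4-methoxy-5-methylphenyl]-2-methylpropan-1-one | CCOc1cc(O[Si](C(C)C)(C(C)C)C(C)C)c(Cc2c(OC)c(C)c(OCc3ccccc3)c(C(=O)C(C)C)c2OCc2ccccc2)c(O)c1C | intermediate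
20 | 1-[2,6-bis(benzyloxy)-3-[(4-ethoxy-2,6-dihydroxy-3-methylphenyl)methyl]-4-methoxy-5-methylphenyl]-2-methylpropan-1-one | CCOc1cc(O)c(Cc2c(OC)c(C)c(OCc3ccccc3)c(C(=O)C(C)C)c2OCc2ccccc2)c(O)c1C | intermediate
21 | 3-methylbut-2-enoic acid | CC(C)=CC(=O)O | starting material
22 | 1-[3-(ArCH2)-6-ethoxy-2,4-dihydroxy-5-methylphenyl]-3-methylbut-2-en-1-one (not isolated) | CCOc1c(C(=O)C=C(C)C)c(O)c(Cc2c(OC)c(C)c(OCc3ccccc3)c(C(=O)C(C)C)c2OCc2ccccc2)c(O)c1C | intermediate
23 | 8-{[2,4-bis(benzyloxy)-6-methoxy-5-methyl-3-(2-methylpropanoyl)phenyl]methyl}-5-ethoxy-7-hydroxy-2,2,6-trimethyl-2,3-dihydro-4H-chromen-4-one | CCOc1c(C)c(O)c(Cc2c(OC)c(C)c(OCc3ccccc3)c(C(=O)C(C)C)c2OCc2ccccc2)c2c1C(=O)CC(C)(C)O2 | intermediate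
24 | mallopallidol, 5,7-dihydroxy-8-{[2,4-dihydroxy-6-methoxy-5-methyl-3-(2-methylpropanoyl)phenyl]methyl}-2,2,6-trimethyl-2,3-dihydro-4H-chromen-4-one | COc1c(C)c(O)c(C(=O)C(C)C)c(O)c1Cc1c(O)c(C)c(O)c2c1OC(C)(C)CC2=O | target

## Step count and least certain steps

Total: 10 steps. Longest linear sequence: 9 steps (steps 1 to 5 and 7 to 10); step 6 is a one-step side branch.

In step 7, the key step, the most likely failure is in the first electrocyclic opening. The 3-ethoxy group makes 14 a vinylogous ester, so opening may need temperatures at which the siloxyalkyne 10 isomerises by 1,3-silyl migration to a C-silyl ketene. Acylation of the new phenol by the vinylketene is a second loss. The fallback sets out from 10 and generates the same vinylketene 15 at room temperature by 1,4-dehydrochlorination instead of ring opening. Ethyl 3-oxopentanoate is converted with HC(OEt)3 and catalytic H2SO4 into ethyl (2E)-3-ethoxypent-2-enoate F1. This is saponified with NaOH and carefully acidified with cold dilute HCl to (2E)-3-ethoxypent-2-enoic acid F2, which (COCl)2 converts into (2E)-3-ethoxypent-2-enoyl chloride F3. Slow addition of F3 to 10 and Et3N in toluene should give the cycloadduct 16 directly, and brief heating then completes the cascade. The route is rejoined at 19.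

In step 5, the risks are competing enolisation of the ring A ketone, addition of the ynolate to it, or deprotonation at the doubly activated benzylic-propargylic methylene with propargyl-to-allenyl isomerisation. The fallback sets out from 7 and masks the carbonyl. LiAlH4 in THF reduces 7 to 1-[2,6-bis(benzyloxy)-4-methoxy-3-methyl-5-(prop-2-yn-1-yl)phenyl]-2-methylpropan-1-ol F4 (racemic), and Et3SiOTf with 2,6-lutidine gives its triethylsilyl ether F5. The acetylide oxidation and silylation of step 5 then give the siloxyalkyne F6, and thermolysis with 14 as in step 7 gives the benzannulated triethylsilyl ether F7. HF·pyridine in THF/pyridine should remove the alkyl silyl ether in preference to the aryl one and give the carbinol F8. Swern oxidation ((COCl)2, DMSO, Et3N) restores the ketone; the hindered phenol has both ortho positions blocked and should survive. The route is rejoined at 19.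

In step 3, the risks are O-propargylation in place of C-alkylation, and base-induced cycloisomerisation of the ortho-propargyl phenoxide of 6 to a 2-methylbenzofuran. The fallback sets out from 4 and replaces phenoxide alkylation by electrophilic aromatic substitution. Benzylation (BnBr, Cs2CO3, DMF) gives 1-[2,6-bis(benzyloxy)-4-methoxy-3-methylphenyl]-2-methylpropan-1-one F9. A Nicholas reaction with Co2(CO)6(HC≡CCH2OH) and BF3·OEt2 in CH2Cl2 at the only free ring position gives the hexacarbonyldicobalt alkyne complex F10, which is the Co2(CO)6 complex of 7. Oxidative decomplexation with Fe(NO3)3·9H2O in ethanol releases the alkyne. The route is rejoined at 7, bypassing 6.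

In step 9, the risk is acid-induced damage: ipso-protonation at C8 with scission of the methylene bridge, loss of ring A benzyl ethers with benzylation at C4a, or O-acylation that does not proceed to the ketone. The hotter protic variants (P2O5 in CH3SO3H, BF3·OEt2 at 70 °C) are avoided for this reason. The fallback sets out from 20 and builds the pyranone in two milder operations. Acetic anhydride and BF3·OEt2 at 0 °C to room temperature give the C4a acetyl compound 1-[3-(ArCH2)-6-ethoxy-2,4-dihydroxy-5-methylphenyl]ethan-1-one F11; any phenyl acetate is cleaved in the next operation. Kabbe condensation of F11 with acetone and pyrrolidine in methanol closes the 2,2-dimethylpyranone through enamine aldol condensation and oxa-Michael addition of the C8a hydroxyl. The route is rejoined at 23.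

In step 10, the risk is over-dealkylation, that is loss of the ring A methyl ether. Its oxygen is twisted out of conjugation by two ortho substituents and is more Lewis basic than an ordinary anisole oxygen. The opposite risk is incomplete cleavage of the chelated ethyl ether. The fallback sets out from 23 and separates the two tasks. Hydrogenolysis (H2, Pd/C (palladium on carbon), ethyl acetate) removes the benzyl groups and gives 5-O-ethylmallopallidol F12. MgI2 in diethyl ether/toluene, a reagent specific for ethers ortho to a carbonyl group, then removes the ethyl group of F12. The route is rejoined at 24.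

In step 6, the risk is amine-catalysed dimerisation of methylketene outrunning its capture by ethoxyacetylene. The fallback sets out from 12 and uses a more electrophilic ketene. 2-Chloropropanoyl chloride and Et3N generate chloro(methyl)ketene F13, which should add to 12 to give 4-chloro-3-ethoxy-4-methylcyclobut-2-en-1-one F14. Reductive dechlorination of F14 with Zn, AcOH and tetramethylethylenediamine in ethanol then gives the cyclobutenone. The route is rejoined at 14.

## Further compounds

F1 | step 7 | ethyl (2E)-3-ethoxypent-2-enoate | CCOC(=O)/C=C(/OCC)CC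
F2 | step 7 | (2E)-3-ethoxypent-2-enoic acid | OC(=O)/C=C(/OCC)CC
F3 | step 7 | (2E)-3-ethoxypent-2-enoyl chloride | ClC(=O)/C=C(/OCC)CC
F4 | step 5 | 1-[2,6-bis(benzyloxy)-4-methoxy-3-methyl-5-(prop-2-yn-1-yl)phenyl]-2-methylpropan-1-ol (racemic) | CC(C)C(O)c1c(OCc2ccccc2)c(CC#C)c(OC)c(C)c1OCc1ccccc1
F5 | step 5 | triethylsilyl ether of F4 (racemic) | CC[Si](CC)(CC)OC(C(C)C)c1c(OCc2ccccc2)c(CC#C)c(OC)c(C)c1OCc1ccccc1
F6 | step 5 | siloxyalkyne from F5, triethylsilyl ether of the carbinol analogue of 10 (racemic) | CC[Si](CC)(CC)OC(C(C)C)c1c(OCc2ccccc2)c(CC#CO[Si](C(C)C)(C(C)C)C(C)C)c(OC)c(C)c1OCc1ccccc1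
F7 | step 5 | benzannulation product from F6, triethylsilyl ether of the carbinol analogue of 19 (racemic) | CCOc1cc(O[Si](C(C)C)(C(C)C)C(C)C)c(Cc2c(OC)c(C)c(OCc3ccccc3)c(C(O[Si](CC)(CC)CC)C(C)C)c2OCc2ccccc2)c(O)c1C
F8 | step 5 | carbinol analogue of 19 (racemic) | CCOc1cc(O[Si](C(C)C)(C(C)C)C(C)C)c(Cc2c(OC)c(C)c(OCc3ccccc3)c(C(O)C(C)C)c2OCc2ccccc2)c(O)c1C
F9 | step 3 | 1-[2,6-bis(benzyloxy)-4-methoxy-3-methylphenyl]-2-methylpropan-1-one | CC(C)C(=O)c1c(OCc2ccccc2)cc(OC)c(C)c1OCc1ccccc1
F10 | step 3 | hexacarbonyldicobalt complex of alkyne 7 | CC(C)C(=O)c1c(OCc2ccccc2)c(CC23[CH]4[Co]2(=C=O)(=C=O)(=C=O)[Co]34(=C=O)(=C=O)=C=O)c(OC)c(C)c1OCc1ccccc1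
F11 | step 9 | 1-[3-(ArCH2)-6-ethoxy-2,4-dihydroxy-5-methylphenyl]ethan-1-one | CCOc1c(C(C)=O)c(O)c(Cc2c(OC)c(C)c(OCc3ccccc3)c(C(=O)C(C)C)c2OCc2ccccc2)c(O)c1C
F12 | step 10 | 5-O-ethylmallopallidol | CCOc1c(C)c(O)c(Cc2c(OC)c(C)c(O)c(C(=O)C(C)C)c2O)c2c1C(=O)CC(C)(C)O2
F13 | step 6 | chloro(methyl)ketene (2-chloroprop-1-en-1-one; not isolated) | CC(Cl)=C=O
F14 | step 6 | 4-chloro-3-ethoxy-4-methylcyclobut-2-en-1-one (racemic) | CCOC1=CC(=O)C1(C)Cl
A1 | alternative 1 | 5,7-bis(benzyloxy)-8-{[2,4-bis(benzyloxy)-6-methoxy-5-methylphenyl]methyl}-4-methoxy-6-methyl-2H-chromen-2-one | COc1cc(=O)oc2c(Cc3c(OC)c(C)c(OCc4ccccc4)cc3OCc3ccccc3)c(OCc3ccccc3)c(C)c(OCc3ccccc3)c12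
A2 | alternative 1 | 3,5-bis(benzyloxy)-2-{[2,4-bis(benzyloxy)-6-methoxy-5-methylphenyl]methyl}-6-[(1E)-3-hydroxy-1-methoxy-3-methylbut-1-en-1-yl]-4-methylphenol | CO/C(=C/C(C)(C)O)c1c(O)c(Cc2c(OC)c(C)c(OCc3ccccc3)cc2OCc2ccccc2)c(OCc2ccccc2)c(C)c1OCc1ccccc1
A3 | alternative 2 | 5,7-bis(benzyloxy)-8-[(2-ethoxy-4-oxocyclobut-1-en-1-yl)methyl]-2,2,6-trimethyl-2,3-dihydro-4H-chromen-4-one | CCOC1=C(Cc2c(OCc3ccccc3)c(C)c(OCc3ccccc3)c3c2OC(C)(C)CC3=O)C(=O)C1
A4 | alternative 2 | 1-methoxyprop-1-yne | CC#COC
A5 | alternative 2 | 5,7-bis(benzyloxy)-8-[(6-ethoxy-4-hydroxy-2-methoxy-3-methylphenyl)methyl]-2,2,6-trimethyl-2,3-dihydro-4H-chromen-4-one | CCOc1cc(O)c(C)c(OC)c1Cc1c(OCc2ccccc2)c(C)c(OCc2ccccc2)c2c1OC(C)(C)CC2=O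
A6 | alternative 3 | 3,5-bis(benzyloxy)-2-{[2,4-bis(benzyloxy)-6-methoxy-5-methyl-3-(2-methylpropanoyl)phenyl]methyl}-4-methyl-6-(trimethylsilyl)phenyl trifluoromethanesulfonate | C[Si](C)(C)c1c(OS(=O)(=O)C(F)(F)F)c(Cc2c(OC)c(C)c(OCc3ccccc3)c(C(=O)C(C)C)c2OCc2ccccc2)c(OCc2ccccc2)c(C)c1OCc1ccccc1
A7 | alternative 3 | 3-methylbutanoic acid | CC(C)CC(=O)O
A8 | alternative 3 | 1-[2,4-bis(benzyloxy)-5-{[2,4-bis(benzyloxy)-6-methoxy-5-methyl-3-(2-methylpropanoyl)phenyl]methyl}-6-hydroxy-3-methylphenyl]-3-methylbutan-1-one | CC(C)CC(=O)c1c(O)c(Cc2c(OC)c(C)c(OCc3ccccc3)c(C(=O)C(C)C)c2OCc2ccccc2)c(OCc2ccccc2)c(C)c1OCc1ccccc1
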